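Ring numbering: C1 = C(CH3)(CH=CHCl), C2 = CH2, C3 = C(Cl)(CH2Br), C4 = CHBr, C5 = CH2, C6 = CHCl. In the target C3–Cl, C4–Br, C6–Cl and the chlorovinyl group lie on one ring face, CH3 and CH2Br on the other.
Cuts, last made first: C4–Br and C3–Cl (cis, so a syn-bromochlorination of a C3=C4 alkene, not an anti addition); the CH2–Br bond (allylic transposition that also removes a helper oxygen from C4); the exocyclic C3–CH2 bond (alpha-methylenation); the chlorovinyl C=C (Takai); finally C5–C6 and C2–C1 together in one [4+2] cycloaddition.
Enabling feature: in the cyclohexane ring the adjacent stereocentres C1 and C6 are flanked by the bare methylenes C2 and C5. These lead to the vicinally dihalogenated pair C3/C4, a latent ring alkene. The ring is therefore a butadiene (C2–C5) plus a two-carbon unit C1=C6 that already carries CH3, Cl and a formyl group as chlorovinyl precursor.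
Helper: a silyloxy group on C4 makes C5 the nucleophilic diene terminus and enforces the pairing C5–C6/C2–C1, which a 2-(halomethyl)butadiene would not give. It serves to bring in the exocyclic carbon (steps 6 and 7) and leaves in step 8.
Forward: dienophile (steps 1 and 2) and diene (step 3) are made separately. The only ring arises in step 4, followed by the side chain (step 5), the C3 carbon (steps 6 to 8) and the last two halogens (step 9).
Stereochemistry: C1/C6 relative from the Z geometry of the dienophile, absolute from a chiral cationic oxazaborolidine; the E-chloroalkene from the Takai reaction; C3 and C4 from substrate-controlled trans-diaxial chloroselenenylation followed by SN2 inversion at C4.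

Key step: step 4

Assumption: the sense of induction in step 4 is taken from the accepted pre-transition-state model for alpha-substituted enals on cationic oxazaborolidines, which calls for the (R)-diphenylprolinol-derived catalyst. Should the antipode form, the (S)-catalyst is used and nothing else changes.

Step 1
Reactants: 1 prop-2-yn-1-ol
Product: 3 (Z)-3-chloro-2-methylprop-2-en-1-ol, via alkenylmagnesium alkoxide 2 (not isolated)
Conditions: MeMgBr (3 equiv), CuI (10 mol %), THF–Et2O, −10 °C to rt; then NCS (2 equiv), −30 °C to rt; aq NH4Cl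
Reagents that add atoms: methylmagnesium bromide, C[Mg]Br; N-chlorosuccinimide, O=C1CCC(=O)N1Cl
Why: Copper-catalysed anti-carbomagnesiation of the magnesium propargylate puts methyl on the internal carbon and magnesium on the terminal carbon cis to CH2O (five-membered chelate), and electrophilic chlorination of the alkenyl–magnesium bond with retention fixes the Z-chloroalkene that later becomes the cis C1/C6 relationship.

Step 2
Reactants: 3 (Z)-3-chloro-2-methylprop-2-en-1-ol
Product: 4 (Z)-3-chloro-2-methylprop-2-enal
Conditions: activated MnO2 (15 equiv), CH2Cl2, rt; filtered, used as a concentrated solution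
Reagents that add atoms: none
Why: Allylic oxidation on MnO2 is neutral and heterogeneous, so the Z geometry and the vinylic chloride should survive.

Step 3
Reactants: 5 but-3-en-2-one (methyl vinyl ketone)
Product: 6 2-(triisopropylsilyloxy)buta-1,3-diene
Conditions: TIPSOTf (1.05 equiv), Et3N (1.5 equiv), CH2Cl2, 0 °C to rt
Reagents that add atoms: triisopropylsilyl triflate, CC(C)[Si](C(C)C)(C(C)C)OS(=O)(=O)C(F)(F)F
Why: Soft enolisation (silyl triflate/amine) of the methyl ketone can only deprotonate the methyl group and gives the cross-conjugated 2-silyloxydiene.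

Step 4
Reactants: 4 (Z)-3-chloro-2-methylprop-2-enal; 6 2-(triisopropylsilyloxy)buta-1,3-diene
Product: 7 (1R,6R)-6-chloro-1-methyl-4-(triisopropylsilyloxy)cyclohex-3-ene-1-carbaldehyde
Conditions: (R)-3,3-diphenyl-1-(2-methylphenyl)tetrahydro-1H,3H-pyrrolo[1,2-c][1,3,2]oxazaborole (20 mol %), HN(SO2CF3)2 (18 mol %), 6 (1.5 equiv), CH2Cl2, −78 to −40 °C
Reagents that add atoms: none
Why: The protonated oxazaborolidine binds the formyl oxygen of 4 (s-trans enal, formyl C–H···O contact) and lowers its LUMO, and 6 adds in a concerted but asynchronous Diels–Alder reaction, the closest known reaction type being the cationic-oxazaborolidine-catalysed cycloaddition of alpha-substituted enals with 2-silyloxybutadienes. The six-membered carbocycle is closed in an intermolecular suprafacial [π4s+π2s] mode, with C5–C6 bond formation running ahead of C2–C1. Regiochemistry: the silyloxy group on C4 makes C5 the nucleophilic diene terminus, which pairs with the electrophilic beta-carbon C6 of the enal so that the formyl-bearing C1 ends 1,4 to C4, whereas a diene carrying only the future CH2Br carbon on C3 would pair C2 with C6. The relative configuration at C1/C6 (formyl cis to chlorine) is copied stereospecifically from the Z alkene of 4, and endo/exo topology has no consequence because both diene termini are CH2. The absolute configuration (1R,6R) comes from the catalyst, whose aryl group shields one face of the bound enal. The step needs ring closure to outrun loss of chloride from a stepwise Michael-type intermediate, which low temperature, the non-polar medium and rapid charge recombination should secure; it also installs the neopentylic C6–Cl bond that substitution chemistry could hardly make.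

Step 5
Reactants: 7 (1R,6R)-6-chloro-1-methyl-4-(triisopropylsilyloxy)cyclohex-3-ene-1-carbaldehyde
Product: 8 {[(4R,5R)-5-chloro-4-[(E)-2-chloroethenyl]-4-methylcyclohex-1-en-1-yl]oxy}triisopropylsilane
Conditions: CrCl2 (6 equiv), CHCl3 (2.5 equiv), THF, 65 °C
Reagents that add atoms: chloroform, ClC(Cl)Cl
Why: Takai olefination: the geminal dichromium species from CHCl3 adds to the non-enolisable aldehyde and eliminates to the E-chloroalkene, while the secondary alkyl chloride and the bulky silyl enol ether should be inert to CrCl2.

Step 6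
Reactants: 8 {[(4R,5R)-5-chloro-4-[(E)-2-chloroethenyl]-4-methylcyclohex-1-en-1-yl]oxy}triisopropylsilane
Product: 11 (4R,5R)-5-chloro-4-[(E)-2-chloroethenyl]-4-methyl-2-methylidenecyclohexan-1-one, via Mannich base 9 (not isolated), via methiodide 10 (not isolated)
Conditions: CH2=NMe2+ I− (1.5 equiv), CH2Cl2, rt; MeI (10 equiv), rt; then aq NaHCO3–CH2Cl2, rt
Reagents that add atoms: N,N-dimethylmethyleneiminium iodide (Eschenmoser's salt), C=[N+](C)C.[I-]; iodomethane, CI (its methyl group stays only in intermediate 10)
Why: Regiospecific Mannich reaction at C3, the only nucleophilic carbon of the silyl enol ether, then exhaustive methylation and Hofmann-type beta-elimination give the alpha-methylene ketone; the ammonium group leaves much faster than the C6 chloride, so bicarbonate suffices, and the transient C3 stereocentre is erased.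

Step 7
Reactants: 11 (4R,5R)-5-chloro-4-[(E)-2-chloroethenyl]-4-methyl-2-methylidenecyclohexan-1-one
Product: 12 (4R,5R)-5-chloro-4-[(E)-2-chloroethenyl]-4-methyl-2-methylidenecyclohexan-1-ol (carbinol epimers, both serve)
Conditions: NaBH4, CeCl3·7H2O, MeOH, −78 to −40 °C
Reagents that add atoms: none
Why: Luche reduction delivers hydride 1,2 to the enone faster than enolisation toward C5 can expel chloride, and the configuration of the new carbinol carbon is irrelevant because step 8 erases it.

Step 8
Reactants: 12 (4R,5R)-5-chloro-4-[(E)-2-chloroethenyl]-4-methyl-2-methylidenecyclohexan-1-ol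
Product: 13 (4R,5R)-1-(bromomethyl)-4-chloro-5-[(E)-2-chloroethenyl]-5-methylcyclohex-1-ene
Conditions: PBr3 (0.4 equiv), Et2O, −10 °C to rt
Reagents that add atoms: phosphorus tribromide, BrP(Br)Br
Why: Allylic substitution with transposition (SN2′ on the bromophosphite, plus bromide-mediated equilibration of any secondary bromide) gives the thermodynamically preferred primary allylic bromide with the trisubstituted ring alkene, which removes the helper oxygen from C4 and creates the CH2Br group.

Step 9
Reactants: 13 (4R,5R)-1-(bromomethyl)-4-chloro-5-[(E)-2-chloroethenyl]-5-methylcyclohex-1-ene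
Product: 16 (1S,2S,4R,5R)-2-bromo-1-(bromomethyl)-1,4-dichloro-5-[(E)-2-chloroethenyl]-5-methylcyclohexane, via chloro selenide 14 (not isolated), via selenium dibromide 15 (not isolated)
Conditions: PhSeCl (1.05 equiv), CH2Cl2–MeCN, −20 °C to rt; Br2 (1.1 equiv), −40 °C; Bu4NBr (3 equiv), −40 °C to rt
Reagents that add atoms: benzeneselenenyl chloride, Cl[Se]c1ccccc1; bromine, BrBr
Why: Proposed new method: PhSeCl adds reversibly and anti across C3=C4 (the electron-poor chlorovinyl group stays untouched), and equilibration should collect adduct 14 with selenium on the secondary C4 (face of the C1 methyl group) and chloride on the tertiary C3 (opposite face), the only isomer with PhSe and Cl trans-diaxial while CH2Br and C6–Cl stay equatorial. Br2 then oxidises selenium to the tetravalent dibromide 15, which can no longer form a seleniranium ion but is an excellent axial nucleofuge, so bromide displaces it by SN2 with inversion and places C4–Br cis to C3–Cl. The closest known reaction types are the selenium-mediated syn-dichlorination of 1,2-disubstituted alkenes (same sequence of anti addition, oxidation and invertive displacement) and the bromolysis of secondary alkyl phenyl selenides with inversion; new are the mixed halogen pair on a trisubstituted alkene and the tertiary chloride next to the displacement site.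

Compound list
1 | prop-2-yn-1-ol | C#CCO | starting material
2 | bromomagnesium (Z)-3-(bromomagnesio)-2-methylprop-2-en-1-olate (Mg cis to CH2O) | Br[Mg]/C=C(/C)CO[Mg]Br | intermediate
3 | (Z)-3-chloro-2-methylprop-2-en-1-ol | Cl/C=C(/C)CO | intermediate
4 | (Z)-3-chloro-2-methylprop-2-enal | Cl/C=C(/C)C=O | intermediate
5 | but-3-en-2-one | CC(=O)C=C | starting material
6 | 2-(triisopropylsilyloxy)buta-1,3-diene | C=CC(=C)O[Si](C(C)C)(C(C)C)C(C)C | intermediate
7 | (1R,6R)-6-chloro-1-methyl-4-(triisopropylsilyloxy)cyclohex-3-ene-1-carbaldehyde | C[C@]1(C=O)CC=C(O[Si](C(C)C)(C(C)C)C(C)C)C[C@H]1Cl | intermediate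
8 | {[(4R,5R)-5-chloro-4-[(E)-2-chloroethenyl]-4-methylcyclohex-1-en-1-yl]oxy}triisopropylsilane | C[C@]1(/C=C/Cl)CC=C(O[Si](C(C)C)(C(C)C)C(C)C)C[C@H]1Cl | intermediate
9 | (4R,5R)-5-chloro-4-[(E)-2-chloroethenyl]-2-[(dimethylamino)methyl]-4-methylcyclohexan-1-one (C2 epimers) | C[C@]1(/C=C/Cl)CC(CN(C)C)C(=O)C[C@H]1Cl | intermediate
10 | {(4R,5R)-5-chloro-4-[(E)-2-chloroethenyl]-4-methyl-2-oxocyclohexyl}methyl-trimethylammonium iodide (epimers at the ring carbon bearing CH2N) | C[C@]1(/C=C/Cl)CC(C[N+](C)(C)C)C(=O)C[C@H]1Cl.[I-] | intermediate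
11 | (4R,5R)-5-chloro-4-[(E)-2-chloroethenyl]-4-methyl-2-methylidenecyclohexan-1-one | C[C@]1(/C=C/Cl)CC(=C)C(=O)C[C@H]1Cl | intermediate
12 | (4R,5R)-5-chloro-4-[(E)-2-chloroethenyl]-4-methyl-2-methylidenecyclohexan-1-ol (C1 epimers) | C[C@]1(/C=C/Cl)CC(=C)C(O)C[C@H]1Cl | intermediate
13 | (4R,5R)-1-(bromomethyl)-4-chloro-5-[(E)-2-chloroethenyl]-5-methylcyclohex-1-ene | C[C@]1(/C=C/Cl)CC(CBr)=CC[C@H]1Cl | intermediate
14 | [(1R,2R,4R,5R)-2-(bromomethyl)-2,5-dichloro-4-[(E)-2-chloroethenyl]-4-methylcyclohexyl](phenyl)selane | C[C@]1(/C=C/Cl)C[C@](Cl)(CBr)[C@H]([Se]c2ccccc2)C[C@H]1Cl | intermediate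
15 | dibromo[(1R,2R,4R,5R)-2-(bromomethyl)-2,5-dichloro-4-[(E)-2-chloroethenyl]-4-methylcyclohexyl](phenyl)-λ4-selane | C[C@]1(/C=C/Cl)C[C@](Cl)(CBr)[C@H]([Se](Br)(Br)c2ccccc2)C[C@H]1Cl | intermediate
16 | (1S,2S,4R,5R)-2-bromo-1-(bromomethyl)-1,4-dichloro-5-[(E)-2-chloroethenyl]-5-methylcyclohexane | C[C@]1(/C=C/Cl)C[C@](Cl)(CBr)[C@@H](Br)C[C@H]1Cl | target

Total step count: 9. Longest linear sequence: 8 (steps 1, 2, 4, 5, 6, 7, 8, 9).

Steps most likely to fail

Risk 1 (step 9). Several processes may interfere.
- Chloride may open the seleniranium ion at C4, because the CH2Br group disfavours positive charge on C3.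
- The tertiary chloride may lose HCl.
- The addition may reverse after oxidation, followed by ordinary anti-bromination.
- Halide may exchange at C3.
- The axial chlorine may participate during the displacement, which gives retention.

The fallback uses known chemistry, sets out from 13 and comes back at 16. mCPBA (NaHCO3, CH2Cl2, 0 °C) should epoxidise the ring alkene on the face of the C1 methyl group, away from C6–Cl and the chlorovinyl group. This gives 1-(bromomethyl)-4-chloro-3-[(E)-2-chloroethenyl]-3-methyl-7-oxabicyclo[4.1.0]heptane F1. HCl in CHCl3 (or TiCl4, CH2Cl2, −78 °C) opens it trans-diaxially at the tertiary carbon to the chlorohydrin (1R,2R,4R,5R)-2-(bromomethyl)-2,5-dichloro-4-[(E)-2-chloroethenyl]-4-methylcyclohexan-1-ol F2. Ph3PBr2 (MeCN–CH2Cl2, 0 °C to rt) then displaces the activated axial oxygen with inversion to give 16. This is the stepwise form of the known conversion of cyclohexene oxide into cis-1,2-dihalocyclohexanes with dihalotriphenylphosphoranes.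

Risk 2 (step 4). The polarised diene may react stepwise (Mukaiyama–Michael addition) with expulsion of chloride instead of ring closure. The enal may isomerise from Z to E on the strong acid. Facial selectivity may also be poor, because the Z-chlorine sits near the binding site.

The fallback sets out from 4 and 6 and comes back at 7. It replaces catalyst control by an uncatalysed, concerted cycloaddition followed by resolution. Heating 4 and 6 (toluene, BHT, 110 °C, sealed tube) should give 7 together with its enantiomer (1S,6S)-6-chloro-1-methyl-4-(triisopropylsilyloxy)cyclohex-3-ene-1-carbaldehyde F3. Condensation with (1R,2R)-N,N'-dimethyl-1,2-diphenylethane-1,2-diamine (Et2O, 4 Å molecular sieves, rt) gives two diastereomeric aminals: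
- (4R,5R)-2-[(1R,6R)-6-chloro-1-methyl-4-(triisopropylsilyloxy)cyclohex-3-en-1-yl]-1,3-dimethyl-4,5-diphenylimidazolidine F4
- (4R,5R)-2-[(1S,6S)-6-chloro-1-methyl-4-(triisopropylsilyloxy)cyclohex-3-en-1-yl]-1,3-dimethyl-4,5-diphenylimidazolidine F5

These are separated by chromatography, and brief treatment of the first with cold dilute aqueous HCl–Et2O returns 7.

Risk 3 (step 6). The beta-chloro ketone may lose HCl across C5–C6 under the influence of the amine or the base. The Mannich reaction of the bulky silyl enol ether may be sluggish, and the alpha-methylene ketone may dimerise.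

The fallback sets out from 8 and comes back at 11, and it avoids base altogether. Phenylthiomethylation of the silyl enol ether (PhSCH2Cl, ZnBr2 cat., CH2Cl2, rt) gives (4R,5R)-5-chloro-4-[(E)-2-chloroethenyl]-4-methyl-2-[(phenylsulfanyl)methyl]cyclohexan-1-one F6. mCPBA (1 equiv, CH2Cl2, −78 °C) gives the sulfoxide (4R,5R)-5-chloro-4-[(E)-2-chloroethenyl]-4-methyl-2-[(phenylsulfinyl)methyl]cyclohexan-1-one F7. Thermal syn-elimination (toluene, CaCO3, 100 °C), for which C3–H is the only beta-hydrogen, gives 11.

Further compounds
F1 | step 9 | 1-(bromomethyl)-4-chloro-3-[(E)-2-chloroethenyl]-3-methyl-7-oxabicyclo[4.1.0]heptane, oxirane oxygen cis to the ring methyl group | C[C@]1(/C=C/Cl)C[C@]2(CBr)O[C@@H]2C[C@H]1Cl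
F2 | step 9 | (1R,2R,4R,5R)-2-(bromomethyl)-2,5-dichloro-4-[(E)-2-chloroethenyl]-4-methylcyclohexan-1-ol | C[C@]1(/C=C/Cl)C[C@](Cl)(CBr)[C@H](O)C[C@H]1Cl
F3 | step 4 | (1S,6S)-6-chloro-1-methyl-4-(triisopropylsilyloxy)cyclohex-3-ene-1-carbaldehyde | C[C@@]1(C=O)CC=C(O[Si](C(C)C)(C(C)C)C(C)C)C[C@@H]1Cl
F4 | step 4 | (4R,5R)-2-[(1R,6R)-6-chloro-1-methyl-4-(triisopropylsilyloxy)cyclohex-3-en-1-yl]-1,3-dimethyl-4,5-diphenylimidazolidine | C[C@]1(C2N(C)[C@H](c3ccccc3)[C@@H](c3ccccc3)N2C)CC=C(O[Si](C(C)C)(C(C)C)C(C)C)C[C@H]1Cl
F5 | step 4 | (4R,5R)-2-[(1S,6S)-6-chloro-1-methyl-4-(triisopropylsilyloxy)cyclohex-3-en-1-yl]-1,3-dimethyl-4,5-diphenylimidazolidine | C[C@@]1(C2N(C)[C@H](c3ccccc3)[C@@H](c3ccccc3)N2C)CC=C(O[Si](C(C)C)(C(C)C)C(C)C)C[C@@H]1Cl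
F6 | step 6 | (4R,5R)-5-chloro-4-[(E)-2-chloroethenyl]-4-methyl-2-[(phenylsulfanyl)methyl]cyclohexan-1-one (C2 epimers) | C[C@]1(/C=C/Cl)CC(CSc2ccccc2)C(=O)C[C@H]1Cl
F7 | step 6 | (4R,5R)-5-chloro-4-[(E)-2-chloroethenyl]-4-methyl-2-[(phenylsulfinyl)methyl]cyclohexan-1-one (epimers at C2 and sulfur) | C[C@]1(/C=C/Cl)CC(CS(=O)c2ccccc2)C(=O)C[C@H]1Cl
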